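**Plan**
1. Retrosynthesis: the p-coumarate C1–O bond is cut first (phenol kept as a silyl ether) and the two formyl groups are traced to the 11,12-diol, giving drim-7-ene-1β,11,12-triol. The Δ7 enal is traced to its Δ6 isomer, because C8–H is α to C12=O and the alkene can be moved back into conjugation.
2. Ring B is then a cyclohexene C5–C6=C7–C8–C9–C10 whose C9 carries the electron-withdrawing carbon C11 next to quaternary C10. A retro-[4+2] cuts C5–C10 and C8–C9 and opens both rings to a dodeca-2,8,10-trienoate (dienophile C9=C10, diene C5=C6–C7=C8, tether C1–C4 of ring A).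
3. The triene is cut at C1–C2 (Grignard reagent + aldehyde), C6–C7 (Suzuki–Miyaura) and C5=C6 (Takai), back to α,α-dimethyl-γ-butyrolactone.
4. Forward: the chain is built linearly, rings A and B arise together in one intramolecular Diels–Alder reaction, then alkene shift, reduction, selective protection, esterification and oxidation follow.
5. Stereochemistry: C1 (R) comes from a CBS reduction; C5, C9 and C10 come from C1 and the alkene geometries in the cycloaddition; the E-cinnamate comes from p-coumaric acid.

Key step: step 8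

Remark: drimane numbering is used (ring carbons C1–C10, C11 on C9, C12 on C8, C15 the methyl on C10); the target is read as (1R,5S,9R,10S), i.e. 1β-acyloxy, 5α-H, 9β-CHO, 10β-CH3, and all bicyclic intermediates share this trans-decalin configuration.

**Step 1**
Reactants: 1 3,3-dimethyloxolan-2-one (α,α-dimethyl-γ-butyrolactone)
Product: 2 ethyl 4-bromo-2,2-dimethylbutanoate
Conditions: HBr (gas, saturated), EtOH, 0 °C → rt
Reagents that add atoms: hydrogen bromide (Br); ethanol (CCO)
Why: Acid-mediated lactone opening in which bromide displaces the protonated ring oxygen at the unhindered primary O–CH2 carbon (SN2) and the acid is esterified in situ (Fischer esterification), as in the standard preparation of ethyl 4-bromobutanoate from γ-butyrolactone.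

**Step 2**
Reactants: 2 ethyl 4-bromo-2,2-dimethylbutanoate
Product: 3 4-bromo-2,2-dimethylbutanal
Conditions: iBu2AlH (1.1 equiv), CH2Cl2, −78 °C; aq. potassium sodium tartrate (KNaC4H4O6)
Reagents that add atoms: none
Why: Partial ester reduction with iBu2AlH at low temperature, where the α-quaternary centre stabilises the tetrahedral aluminium hemiacetal against over-reduction and the primary bromide is inert.

**Step 3**
Reactants: 3 4-bromo-2,2-dimethylbutanal
Product: 4 (E)-5-bromo-1-iodo-3,3-dimethylpent-1-ene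
Conditions: CrCl2 (6 equiv), CHI3 (2 equiv), THF, 0 °C → rt
Reagents that add atoms: iodoform (IC(I)I)
Why: Takai olefination, in which the geminal dichromium species adds to the non-enolisable aldehyde and eliminates to the (E)-vinyl iodide, while divalent chromium does not reduce the primary alkyl bromide under these conditions.

**Step 4**
Reactants: 4 (E)-5-bromo-1-iodo-3,3-dimethylpent-1-ene; 5 2-[(E)-3,3-diethoxyprop-1-enyl]-4,4,5,5-tetramethyl-1,3,2-dioxaborolane
Product: 6 (2E,4E)-8-bromo-1,1-diethoxy-6,6-dimethylocta-2,4-diene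
Conditions: Pd(PPh3)4 (5 mol%), K3PO4 (3 equiv), THF/H2O (5:1), 50 °C
Reagents that add atoms: none
Why: Suzuki–Miyaura sp2–sp2 coupling with retention of both alkene geometries gives the (E,E)-diene, since zerovalent palladium inserts into the vinyl C–I bond far faster than into the primary C–Br bond and the acetal is stable to aqueous base.

**Step 5**
Reactants: 6 (2E,4E)-8-bromo-1,1-diethoxy-6,6-dimethylocta-2,4-diene; 7 ethyl (E)-3-methyl-4-oxobut-2-enoate
Product: 9 ethyl (2E,8E,10E)-12,12-diethoxy-4-hydroxy-3,7,7-trimethyldodeca-2,8,10-trienoate (racemic), via dienylalkylmagnesium bromide 8 (not isolated)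
Conditions: Mg turnings, I2 (cat.), THF, rt; then added to 7, THF, −78 °C; aq. NH4Cl
Reagents that add atoms: none
Why: Grignard 1,2-addition of a primary alkylmagnesium bromide to the aldehyde, which at −78 °C is far more electrophilic than the conjugated ester or the enoate β-carbon; the acetal and diene are inert and the carbinol centre (C1) forms racemic and is corrected in step 6.

**Step 6**
Reactants: 9 ethyl (2E,8E,10E)-12,12-diethoxy-4-hydroxy-3,7,7-trimethyldodeca-2,8,10-trienoate (racemic)
Product: 11 ethyl (2E,4R,8E,10E)-12,12-diethoxy-4-hydroxy-3,7,7-trimethyldodeca-2,8,10-trienoate, via trienone 10 (not isolated)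
Conditions: Dess–Martin periodinane (1.3 equiv), pyridine (3 equiv), CH2Cl2, 0 °C, cold filtration through silica; then (S)-2-methyl-CBS-oxazaborolidine (0.3 equiv), catecholborane (1.8 equiv), toluene, −78 °C; MeOH
Reagents that add atoms: none
Why: Dess–Martin oxidation followed at once by Corey–Bakshi–Shibata reduction, in which the (S)-oxazaborolidine binds the ketone with the α-methylalkenyl group as the large substituent and delivers hydride to give the (R)-allylic alcohol (C1 of the target); the ketone is kept cold and not stored because it is itself a doubly activated cycloaddition substrate.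

**Step 7**
Reactants: 11 ethyl (2E,4R,8E,10E)-12,12-diethoxy-4-hydroxy-3,7,7-trimethyldodeca-2,8,10-trienoate
Product: 12 ethyl (2E,4R,8E,10E)-4-acetoxy-12,12-diethoxy-3,7,7-trimethyldodeca-2,8,10-trienoate
Conditions: Ac2O, pyridine, DMAP (cat.), CH2Cl2, 0 °C → rt
Reagents that add atoms: acetic anhydride (CC(=O)OC(C)=O)
Why: DMAP-catalysed acetylation of an unhindered secondary allylic alcohol without touching C1; the acetate blocks the hydroxyl in the thermal step, acts there as the directing group, and is later removed in the hydride step.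

**Step 8**
Reactants: 12 ethyl (2E,4R,8E,10E)-4-acetoxy-12,12-diethoxy-3,7,7-trimethyldodeca-2,8,10-trienoate
Product: 13 ethyl 1β-acetoxy-12,12-diethoxydrim-6-en-11-oate (trans-decalin with 5α-H and 10β-CH3; 8β-CH(OEt)2; 9β-CO2Et)
Conditions: toluene (0.01 M), BHT (0.1 equiv), base-washed sealed tube, 170 °C
Reagents that add atoms: none
Why: A concerted, suprafacial thermal [4+2] cycloaddition in which the (8E,10E)-diene C5=C6–C7=C8 adds across the ester-activated C9=C10 bond, forming C5–C10 and C8–C9 in one event and leaving the remaining double bond at C6=C7. The closest known reaction type is the type 1 intramolecular Diels–Alder reaction of terminally ester-activated (2E,8E,10E)-undeca-2,8,10-trienoates, which gives trans-fused octalins and tolerates a methyl group at the ring-fusion carbon. Ring B is closed as the new cyclohexene of the cycloaddition (both new bonds lie in it), and ring A is closed by the C5–C10 bond alone, the four-carbon tether C1–C4 folding into a chair so that the fused and not the bridged mode results. The cis relation of 10β-CH3 and 9β-CO2Et follows from the E geometry of the enoate, the cis relation of H5 and H8 from the E,E-diene, and the trans ring fusion (5α-H against 10β-CH3) from the transition state with the ester endo under the diene. The absolute sense of C5, C8, C9 and C10 is fixed by C1, whose acetoxy group should take the equatorial site of the forming chair, anti to the forming C5–C10 bond, so that one face of the dienophile is exposed. The step needs endo over exo selectivity and one-face selectivity, secured by secondary orbital overlap of the ester, by the chair tether with the equatorial, electron-withdrawing acetoxy group, and by high dilution with a radical inhibitor against dimerisation and polymerisation.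

**Step 9**
Reactants: 13 ethyl 1β-acetoxy-12,12-diethoxydrim-6-en-11-oate
Product: 15 ethyl 1β-acetoxy-12-oxodrim-7-en-11-oate (9β-CO2Et), via β,γ-unsaturated aldehyde 14 (not isolated)
Conditions: p-TsOH·H2O (0.1 equiv), acetone/H2O (9:1), rt; then DBU (0.3 equiv), CH2Cl2, rt
Reagents that add atoms: water (O)
Why: Acid-catalysed acetal hydrolysis, then amidine-base isomerisation of the β,γ-unsaturated aldehyde through its dienolate to the conjugated Δ7 enal (thermodynamic control), which removes the C8 stereocentre while the ester α-hydrogen at C9 is not acidic enough for DBU to remove.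

**Step 10**
Reactants: 15 ethyl 1β-acetoxy-12-oxodrim-7-en-11-oate
Product: 16 drim-7-ene-1β,11,12-triol
Conditions: iBu2AlH (8 equiv), CH2Cl2, −78 → 0 °C; aq. potassium sodium tartrate (KNaC4H4O6)
Reagents that add atoms: none
Why: iBu2AlH reduces the enal 1,2 to the allylic alcohol, the hindered ethyl ester to the primary alcohol and cleaves the acetate in one operation without touching a stereocentre, the usual hydride entry to drim-7-ene-11,12-diols.

**Step 11**
Reactants: 16 drim-7-ene-1β,11,12-triol
Product: 17 11,12-bis(tert-butyldimethylsilyloxy)drim-7-en-1β-ol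
Conditions: TBSCl (2.2 equiv), imidazole (4 equiv), DMF, 0 °C
Reagents that add atoms: tert-butyldimethylsilyl chloride (CC(C)(C)[Si](C)(C)Cl)
Why: Sterically controlled silylation, the two primary hydroxyls reacting far faster than the equatorial C1 hydroxyl, which is neopentylic (next to quaternary C10) and peri to C11.

**Step 12**
Reactants: 18 (E)-4-hydroxycinnamic acid (p-coumaric acid)
Product: 20 (E)-3-[4-(tert-butyldimethylsilyloxy)phenyl]prop-2-enoic acid, via bis-silyl derivative 19 (not isolated)
Conditions: TBSCl (2.5 equiv), imidazole (5 equiv), DMF, rt; then AcOH/THF/H2O (3:1:1), rt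
Reagents that add atoms: tert-butyldimethylsilyl chloride (CC(C)(C)[Si](C)(C)Cl)
Why: Exhaustive silylation of phenol and acid followed by selective hydrolysis of the labile silyl ester in aqueous acetic acid, which leaves the aryl silyl ether and the E-alkene untouched.

**Step 13**
Reactants: 17 11,12-bis(tert-butyldimethylsilyloxy)drim-7-en-1β-ol; 20 (E)-3-[4-(tert-butyldimethylsilyloxy)phenyl]prop-2-enoic acid
Product: 22 11,12-bis(tert-butyldimethylsilyloxy)drim-7-en-1β-yl (E)-3-[4-(tert-butyldimethylsilyloxy)phenyl]prop-2-enoate, via mixed anhydride 21 (not isolated)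
Conditions: 20, 2,4,6-trichlorobenzoyl chloride (1.5 equiv), Et3N (3 equiv), THF, rt; then 17, DMAP (2 equiv), toluene, 60 °C
Reagents that add atoms: none
Why: Yamaguchi esterification, in which DMAP attacks the mixed anhydride at the less hindered cinnamoyl carbonyl and the acylpyridinium acylates the hindered C1 hydroxyl with retention at C1, the C–O bond of the alcohol not being broken.

**Step 14**
Reactants: 22 11,12-bis(tert-butyldimethylsilyloxy)drim-7-en-1β-yl (E)-3-[4-(tert-butyldimethylsilyloxy)phenyl]prop-2-enoate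
Product: 23 11,12-dihydroxydrim-7-en-1β-yl (E)-3-[4-(tert-butyldimethylsilyloxy)phenyl]prop-2-enoate
Conditions: camphorsulfonic acid (0.1 equiv), MeOH/CH2Cl2 (1:1), 0 °C
Reagents that add atoms: none
Why: Acid-catalysed methanolysis removes the two primary alkyl silyl ethers, while the phenolic silyl ether, much less basic at oxygen, survives acid, and the cinnamate is inert at 0 °C.

**Step 15**
Reactants: 23 11,12-dihydroxydrim-7-en-1β-yl (E)-3-[4-(tert-butyldimethylsilyloxy)phenyl]prop-2-enoate
Product: 24 11,12-dioxodrim-7-en-1β-yl (E)-3-[4-(tert-butyldimethylsilyloxy)phenyl]prop-2-enoate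
Conditions: (COCl)2 (4 equiv), DMSO (8 equiv), CH2Cl2, −78 °C; then Et3N (10 equiv), −78 → −30 °C; cold aq. NH4Cl
Reagents that add atoms: none
Why: Swern oxidation activates both primary hydroxyls as alkoxysulfonium ions before base is added, so the dialdehyde forms without the lactol or lactone that stepwise oxidants give from 1,4-diols, and the low temperature and cold neutral quench should preserve the epimerisable 9β-formyl centre.

**Step 16**
Reactants: 24 11,12-dioxodrim-7-en-1β-yl (E)-3-[4-(tert-butyldimethylsilyloxy)phenyl]prop-2-enoate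
Product: 25 (1R,5S,9R,10S)-11,12-dioxodrim-7-en-1-yl (E)-3-(4-hydroxyphenyl)prop-2-enoate (CNP0187624.1)
Conditions: HF·pyridine, pyridine, THF, 0 °C → rt; pH 7 phosphate buffer
Reagents that add atoms: none
Why: Fluoride-mediated cleavage of the aryl Si–O bond under pyridine-buffered, weakly acidic conditions that should neither epimerise C9 nor cleave the cinnamate, releasing the free phenol.

**Compound list**
1 | 3,3-dimethyloxolan-2-one (α,α-dimethyl-γ-butyrolactone) | CC1(C)CCOC1=O | starting material
2 | ethyl 4-bromo-2,2-dimethylbutanoate | CCOC(=O)C(C)(C)CCBr | intermediate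
3 | 4-bromo-2,2-dimethylbutanal | O=CC(C)(C)CCBr | intermediate
4 | (E)-5-bromo-1-iodo-3,3-dimethylpent-1-ene | I/C=C/C(C)(C)CCBr | intermediate
5 | 2-[(E)-3,3-diethoxyprop-1-enyl]-4,4,5,5-tetramethyl-1,3,2-dioxaborolane | CCOC(OCC)/C=C/B1OC(C)(C)C(C)(C)O1 | starting material
6 | (2E,4E)-8-bromo-1,1-diethoxy-6,6-dimethylocta-2,4-diene | CCOC(OCC)/C=C/C=C/C(C)(C)CCBr | intermediate
7 | ethyl (E)-3-methyl-4-oxobut-2-enoate | CCOC(=O)/C=C(\C)C=O | starting material
8 | [(4E,6E)-8,8-diethoxy-3,3-dimethylocta-4,6-dienyl]magnesium bromide | CCOC(OCC)/C=C/C=C/C(C)(C)CC[Mg]Br | intermediate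
9 | ethyl (2E,8E,10E)-12,12-diethoxy-4-hydroxy-3,7,7-trimethyldodeca-2,8,10-trienoate (racemic) | CCOC(=O)/C=C(\C)C(O)CCC(C)(C)/C=C/C=C/C(OCC)OCC | intermediate
10 | ethyl (2E,8E,10E)-12,12-diethoxy-3,7,7-trimethyl-4-oxododeca-2,8,10-trienoate | CCOC(=O)/C=C(\C)C(=O)CCC(C)(C)/C=C/C=C/C(OCC)OCC | intermediate
11 | ethyl (2E,4R,8E,10E)-12,12-diethoxy-4-hydroxy-3,7,7-trimethyldodeca-2,8,10-trienoate | CCOC(=O)/C=C(\C)[C@H](O)CCC(C)(C)/C=C/C=C/C(OCC)OCC | intermediate
12 | ethyl (2E,4R,8E,10E)-4-acetoxy-12,12-diethoxy-3,7,7-trimethyldodeca-2,8,10-trienoate | CCOC(=O)/C=C(\C)[C@H](OC(C)=O)CCC(C)(C)/C=C/C=C/C(OCC)OCC | intermediate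
13 | ethyl 1β-acetoxy-12,12-diethoxydrim-6-en-11-oate (5α-H, 10β-CH3, 8β-CH(OEt)2, 9β-CO2Et) | CC1(C)CC[C@@H](OC(C)=O)[C@]2(C)[C@@H](C(=O)OCC)[C@@H](C(OCC)OCC)C=C[C@@H]12 | intermediate
14 | ethyl 1β-acetoxy-12-oxodrim-6-en-11-oate (8β-CHO, 9β-CO2Et) | CC1(C)CC[C@@H](OC(C)=O)[C@]2(C)[C@@H](C(=O)OCC)[C@@H](C=O)C=C[C@@H]12 | intermediate
15 | ethyl 1β-acetoxy-12-oxodrim-7-en-11-oate (9β-CO2Et) | CC1(C)CC[C@@H](OC(C)=O)[C@]2(C)[C@@H](C(=O)OCC)C(C=O)=CC[C@@H]12 | intermediate
16 | drim-7-ene-1β,11,12-triol | CC1(C)CC[C@@H](O)[C@]2(C)[C@@H](CO)C(CO)=CC[C@@H]12 | intermediate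
17 | 11,12-bis(tert-butyldimethylsilyloxy)drim-7-en-1β-ol | CC1(C)CC[C@@H](O)[C@]2(C)[C@@H](CO[Si](C)(C)C(C)(C)C)C(CO[Si](C)(C)C(C)(C)C)=CC[C@@H]12 | intermediate
18 | (E)-4-hydroxycinnamic acid (p-coumaric acid) | OC(=O)/C=C/c1ccc(O)cc1 | starting material
19 | tert-butyldimethylsilyl (E)-3-[4-(tert-butyldimethylsilyloxy)phenyl]prop-2-enoate | CC(C)(C)[Si](C)(C)OC(=O)/C=C/c1ccc(O[Si](C)(C)C(C)(C)C)cc1 | intermediate
20 | (E)-3-[4-(tert-butyldimethylsilyloxy)phenyl]prop-2-enoic acid | OC(=O)/C=C/c1ccc(O[Si](C)(C)C(C)(C)C)cc1 | intermediate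
21 | (E)-3-[4-(tert-butyldimethylsilyloxy)phenyl]prop-2-enoic 2,4,6-trichlorobenzoic anhydride | O=C(/C=C/c1ccc(O[Si](C)(C)C(C)(C)C)cc1)OC(=O)c1c(Cl)cc(Cl)cc1Cl | intermediate
22 | 11,12-bis(tert-butyldimethylsilyloxy)drim-7-en-1β-yl (E)-3-[4-(tert-butyldimethylsilyloxy)phenyl]prop-2-enoate | CC1(C)CC[C@@H](OC(=O)/C=C/c2ccc(O[Si](C)(C)C(C)(C)C)cc2)[C@]2(C)[C@@H](CO[Si](C)(C)C(C)(C)C)C(CO[Si](C)(C)C(C)(C)C)=CC[C@@H]12 | intermediate
23 | 11,12-dihydroxydrim-7-en-1β-yl (E)-3-[4-(tert-butyldimethylsilyloxy)phenyl]prop-2-enoate | CC1(C)CC[C@@H](OC(=O)/C=C/c2ccc(O[Si](C)(C)C(C)(C)C)cc2)[C@]2(C)[C@@H](CO)C(CO)=CC[C@@H]12 | intermediate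
24 | 11,12-dioxodrim-7-en-1β-yl (E)-3-[4-(tert-butyldimethylsilyloxy)phenyl]prop-2-enoate | CC1(C)CC[C@@H](OC(=O)/C=C/c2ccc(O[Si](C)(C)C(C)(C)C)cc2)[C@]2(C)[C@@H](C=O)C(C=O)=CC[C@@H]12 | intermediate
25 | (1R,5S,9R,10S)-11,12-dioxodrim-7-en-1-yl (E)-3-(4-hydroxyphenyl)prop-2-enoate (1β-p-coumaroyloxypolygodial) | CC1(C)CC[C@@H](OC(=O)/C=C/c2ccc(O)cc2)[C@]2(C)[C@@H](C=O)C(C=O)=CC[C@@H]12 | target

**Step count**
Total steps: 16. Longest linear sequence: 15 (steps 1–11 and 13–16; step 12 is a one-step side branch).

**Steps most likely to fail**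

1. Step 8. The thermal cycloaddition may discriminate poorly between endo and exo (trans against cis fusion) or between the two faces set by C1, or may be slower than thermal degradation of the acetal. The fallback sets out from 12 and comes back at 14: it removes the acetal so that the cycloaddition can be promoted by a Lewis acid at low temperature. The acetal of 12 is hydrolysed (PPTS, acetone/H2O) to the dienal ethyl (2E,4R,8E,10E)-4-acetoxy-3,7,7-trimethyl-12-oxododeca-2,8,10-trienoate F1. Luche reduction (NaBH4, CeCl3·7H2O, MeOH, −40 °C) gives the dienol ethyl (2E,4R,8E,10E)-4-acetoxy-12-hydroxy-3,7,7-trimethyldodeca-2,8,10-trienoate F2, and silylation (TBSCl, imidazole) gives the silyl ether ethyl (2E,4R,8E,10E)-4-acetoxy-12-(tert-butyldimethylsilyloxy)-3,7,7-trimethyldodeca-2,8,10-trienoate F3. Cycloaddition with MeAlCl2 (CH2Cl2, −78 → 0 °C), which should sharpen the endo preference, gives ethyl 1β-acetoxy-12-(tert-butyldimethylsilyloxy)drim-6-en-11-oate F4. Desilylation (HF·pyridine, 0 °C) gives the hydroxy ester ethyl 1β-acetoxy-12-hydroxydrim-6-en-11-oate F5, which is oxidised at once (Dess–Martin periodinane, pyridine) to aldehyde 14 and carried through the DBU stage of step 9 to 15.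

2. Step 13. Acyl transfer to the hindered equatorial C1 hydroxyl (next to quaternary C10, peri to the C11 silyloxymethyl group) may be too slow, so that the mixed anhydride is diverted or decomposes. The fallback sets out from 17 and comes back at 22: it builds the cinnamate on the alcohol by C=C formation. Heating 17 with Meldrum's acid (toluene, 100 °C; acylketene acylation, effective on hindered alcohols) gives the malonic half-ester 3-[11,12-bis(tert-butyldimethylsilyloxy)drim-7-en-1β-yloxy]-3-oxopropanoic acid F6. Knoevenagel–Doebner condensation with 4-hydroxybenzaldehyde (pyridine, piperidine cat., 80 °C) gives the E-configured 11,12-bis(tert-butyldimethylsilyloxy)drim-7-en-1β-yl (E)-3-(4-hydroxyphenyl)prop-2-enoate F7, and silylation of the phenol (TBSCl, imidazole) gives 22.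

3. Step 6. The doubly activated ketone 10 may undergo premature, uncontrolled cycloaddition before it is reduced, or conjugate reduction may compete, eroding yield and enantiopurity. The fallback sets out from 6 (through 8) and 7 and comes back at 11: it avoids the ketone by a catalytic asymmetric alkyl addition to the aldehyde. Grignard reagent 8 is transmetalated with ClTi(OiPr)3 to [(4E,6E)-8,8-diethoxy-3,3-dimethylocta-4,6-dienyl]titanium triisopropoxide F8. This is added to 7 in CH2Cl2 at 0 °C in the presence of Ti(OiPr)4 and a catalytic (R)-configured 3-aryl-H8-BINOL ligand, the enantiomer expected by analogy with aryl aldehydes to give the (R)-carbinol, and so gives 11 directly.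

**Further compounds**
F1 | step 8 | ethyl (2E,4R,8E,10E)-4-acetoxy-3,7,7-trimethyl-12-oxododeca-2,8,10-trienoate | CCOC(=O)/C=C(\C)[C@H](OC(C)=O)CCC(C)(C)/C=C/C=C/C=O
F2 | step 8 | ethyl (2E,4R,8E,10E)-4-acetoxy-12-hydroxy-3,7,7-trimethyldodeca-2,8,10-trienoate | CCOC(=O)/C=C(\C)[C@H](OC(C)=O)CCC(C)(C)/C=C/C=C/CO
F3 | step 8 | ethyl (2E,4R,8E,10E)-4-acetoxy-12-(tert-butyldimethylsilyloxy)-3,7,7-trimethyldodeca-2,8,10-trienoate | CCOC(=O)/C=C(\C)[C@H](OC(C)=O)CCC(C)(C)/C=C/C=C/CO[Si](C)(C)C(C)(C)C
F4 | step 8 | ethyl 1β-acetoxy-12-(tert-butyldimethylsilyloxy)drim-6-en-11-oate | CC1(C)CC[C@@H](OC(C)=O)[C@]2(C)[C@@H](C(=O)OCC)[C@@H](CO[Si](C)(C)C(C)(C)C)C=C[C@@H]12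
F5 | step 8 | ethyl 1β-acetoxy-12-hydroxydrim-6-en-11-oate | CC1(C)CC[C@@H](OC(C)=O)[C@]2(C)[C@@H](C(=O)OCC)[C@@H](CO)C=C[C@@H]12
F6 | step 13 | 3-[11,12-bis(tert-butyldimethylsilyloxy)drim-7-en-1β-yloxy]-3-oxopropanoic acid | CC1(C)CC[C@@H](OC(=O)CC(=O)O)[C@]2(C)[C@@H](CO[Si](C)(C)C(C)(C)C)C(CO[Si](C)(C)C(C)(C)C)=CC[C@@H]12
F7 | step 13 | 11,12-bis(tert-butyldimethylsilyloxy)drim-7-en-1β-yl (E)-3-(4-hydroxyphenyl)prop-2-enoate | CC1(C)CC[C@@H](OC(=O)/C=C/c2ccc(O)cc2)[C@]2(C)[C@@H](CO[Si](C)(C)C(C)(C)C)C(CO[Si](C)(C)C(C)(C)C)=CC[C@@H]12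
F8 | step 6 | [(4E,6E)-8,8-diethoxy-3,3-dimethylocta-4,6-dienyl]titanium triisopropoxide | CCOC(OCC)/C=C/C=C/C(C)(C)CC[Ti](OC(C)C)(OC(C)C)OC(C)C
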